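Late in the north-east run, which is this flask followed so far, target was falling, and I wanted to know what that fall was worth.

| flask | substrate | coupling partner | temperature | remark | time |
|---|---|---|---|---|---|
| north-east | 0.30 M | 0.30 M | 90 °C | the very flask that is asked about, followed so far |  |
| south-west | 0.30 M | 0.20 M | 90 °C | run made earlier |  |
| flask | 0.30 M | 0.300 M | 90 °C |  | 8.0 d |

north-east run (percent of the substrate charged)

| time / d | target / % |
|---|---|
| 1.67 | 27 |
| 3.00 | 24 |
| 5.00 | 21 |
| 6.00 | 16 |

south-west run (percent of the substrate charged)

| time / h | target / % |
|---|---|
| 3.00 | 3 |
| 8.00 | 9 |
| 15.0 | 15 |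
| 40.0 | 23 |

(readings scatter by 2 percentage points)

- midnight: at 8.0 d raise the temperature by 25 K, then wait 8.0 d
- winter: change nothing and wait 8.0 d more
- dawn: at 8.0 d add coupling partner, 50.0% of the amount charged, then wait 8.0 d
- spring: at 8.0 d take out 90% of the target then present, then wait 8.0 d

- what is taken out of target is counted as made
- the earlier runs were read with a standard deviation of 2 percentage points
- additions bring no volume worth counting
- the earlier runs do not show what temperature does; that part of a forecast is a guess

* target, in percent of the substrate first charged, at 8.0 d
* the option that brings most further target ("none" if no option brings more than 2 percentage points) (midnight / winter / dawn / spring / none)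
* target present, with what was taken out counted in, in percent of the substrate first charged, after winter
* target present, with what was taken out counted in, in percent of the substrate first charged, after spring

I let the target's own concentration set the order of its loss: first order, so a fixed fraction goes per day however much target stands there. From the first reading, 27% at 1.67 d, to the last, 16% at 6.00 d, I read a loss constant λ = 0.121 d⁻¹. Folded with the wait Δt = 8.0 d, it gave θ = λΔt = 0.967, the number of e-foldings of target in one wait. Survival over a wait was then exp(−θ) = 0.380.

For this flask I reckoned 12.6% at 8.0 d, then 4.78% after winter. Spring would total 11.8%, a change of −0.78 percentage points.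

θ was enough if nothing refilled target; a refill would leave the flask above these figures. At 40.0 h the south-west run read 23% and the north-east run, with more coupling partner, read 27%, so I expected little from dawn. Heat was a guess, and I chose none.

The forecast gave 13%, 5.5% after winter, 15% after spring, and the choice spring: "Spring is my tentative choice."

The flask gave 15.6% and the choice midnight, worth 8.9 points against 5.9 points for spring, with 10.8% after winter and 21.5% after spring.

    substrate + coupling partner → target, rate k1*[substrate]^1.5*[coupling partner] (k = 3.75 × 10⁻⁵ M⁻¹·⁵ s⁻¹, Ea = 88.0 kJ mol⁻¹)
    target ⇌ isomer of the product (K = 4.60, k = 3.12 × 10⁻⁶ s⁻¹, Ea = 123 kJ mol⁻¹, ΔH = −61.0 kJ mol⁻¹)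
    2 coupling partner → homo dimer (k = 1.36 × 10⁻⁵ M⁻¹ s⁻¹, Ea = 81.0 kJ mol⁻¹)
    (constants at 90 °C)

From 15.6%, exp(−θ) put winter at 5.92%, yet this flask held more than that, 10.8%. Left for ten times the time, the flask held 9.85% at 80.0 d, more than the 0.00257% that λ allowed. The largest single effect on target at 8.0 d was the reaction of target to isomer of the product, both ways: this flask held 15.6%, and the run without that reaction held 51.1%.

The numbers in the tables stem from a simulated flask from invented constants, and the scatter is random.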